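## Structural features

The target is a flavanonol 3-O-methyl ether. Ring A (C4a to C8a, methoxy on C5 and C7) is fused through C4a–C8a to the dihydropyranone ring C (O1, C2, C3, C4=O), and C2 carries ring B, a 2,5-dihydroxy-4-methoxyphenyl group. C2 (R, aryl) and C3 (R, methoxy) are neighbouring stereocentres with their substituents trans. The β-aryloxy ketone can open to a chalcone by retro-oxa-Michael reaction, C3–H is α to the carbonyl, and the methoxyhydroquinone ring B is oxidised to a quinone by air. The carbonyl and the free ring B phenols are therefore best introduced last. Six aromatic oxygens must be told apart: three methyl ethers, two free phenols and the ring oxygen O1. The real difficulty is absolute and relative control of C2 and C3 next to a carbonyl that can epimerise both. Ring A has oxygen on C5, C7 and C8a and carbon on C4a, the pattern of a 2-alkyl-3,5-dialkoxyphenol; a cyclobutenone–alkoxyalkyne benzannulation builds exactly this pattern and leaves the C8a oxygen as the only free phenol, the one needed to close ring C.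

## Logic of the disconnections

30 ⇒ 29. The two O–H bonds of ring B are traced back to O–CH2Ph bonds. The free hydroquinone is sensitive to air and to DDQ, so it is uncovered last; the gain is a ring B that is inert to organolithium, thermal and oxidative steps. The forward step must cleave two benzyl ethers without touching the C4 carbonyl or the benzylic C2–O1 bond, which calls for neutral hydrogenolysis.

29 ⇒ 28 ⇒ 27. The C4=O bond is taken back to C4–OH and then to C4–H. Without the carbonyl, C3 is not enolisable and ring C cannot open, so both stereocentres are safe while the ring is closed; ring A also becomes a plain 2-alkylphenol. The demand is an oxidation that chooses C4–H over C2–H and does not enolise C3 in its second stage.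

27 ⇒ 26 ⇒ 25. The O1–C2 bond is cut and the benzylic hydroxyl is masked as a silyl ether. The cut is made there because the C8a oxygen is the one phenol the annulation leaves free and C2 is an activated secondary carbinol. Ring C gives way to an open chain with two adjacent oxygenated stereocentres. The closure must invert C2, so the chain must be syn (1S,2S) to end as the trans ring, and ionisation of the electron-rich benzylic carbon must be kept in check.

25 ⇒ 20 + 18. Three ring A bonds are cut together: C4a–C8a, C5–C6 and C8–C8a. The substitution pattern of ring A maps onto a four-carbon vinylketene precursor and the two carbons of an ynol ether, and the step separates the C8a oxygen from the two methyl ethers. Ring A disappears into a small commercial-type ring and the end of an acyclic chain. The forward step needs one regiochemistry in the ketene–alkyne addition and neutral thermal conditions that spare the silyl ether, the benzyl ethers and the stereocentres.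

20 ⇒ 19. The O–CH3 bond is exchanged for O–C2H5, because the ethoxy compound is the commercial vinylogous ester. The exchange must not open the strained ring.

18 ⇒ 13 + 16, and 16 ⇒ 14. The bond between the propargylic CH2 (future C4) and the alkyne carbon (future C4a) is cut into an sp3 electrophile and an acetylide. This separates the two-carbon ynol ether, available from 14 by double elimination, from the three-carbon chiral unit. The displacement takes place at a β-oxygenated primary carbon, so a triflate and an amine-free lithium acetylide are required, and the product must be kept from acid.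

13 ⇒ 12 ⇒ 11 ⇒ 10. No skeletal bond is cut; the C–OTf bond, the oxidation level of C1 and the O–Si bond are adjusted. This leads back to an aldol adduct. The reduction must not move the silyl group and the triflate must be made and used cold.

10 ⇒ 7 + 4. The bond between the two stereocentres (future C2–C3) is cut. A syn α-alkoxy-β-hydroxy carbonyl unit is the retron of a glycolate aldol, so both stereocentres come from one step and the C3 methoxy group is present from the start. The forward step needs a Z enolate and the (R) auxiliary to give the (2R,3S) adduct.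

7 ⇒ 5 + 6. The N–acyl bond is cut to the auxiliary and the acid chloride; the forward step is a routine acylation.

4 ⇒ 2 ⇒ 1. The aryl–CHO bond and the two O–benzyl bonds are cut. The formylation must go para to the methoxy group and ortho to a benzyloxy group, the only position activated by two oxygens.

## Other disconnections considered

Alternative 1: The cut removes the C3–O and C4–O bonds and leaves a C3=C4 double bond, so ring C comes from the flav-3-ene A1. Forward, catalytic OsO4 with N-methylmorpholine N-oxide would add to the alkene face opposite the C2 aryl group and give the 2,3-trans-3,4-cis diol A2. The C4 hydroxyl would then be oxidised and the C3 hydroxyl methylated.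
- In its favour: C3 follows from C2 by a dependable steric argument, the C4 oxygen arrives in the same step, and ring A can be bought as a phloroglucinol derivative. On the C4 oxidation level this plan is better than the chosen one, which must oxidise a C–H bond of 27, and it is probably shorter.
- Against it: everything depends on A1 as a single enantiomer. A donor-substituted 2-aryl-2H-chromene can lose its only stereocentre by reversible 6π ring opening to the ortho-quinone methide or by ionisation to the flavylium ion, and no absolute control as direct as the aldol of step 4 is at hand. The C3 methyl ether would have to be made on an α-hydroxy ketone that opens and epimerises under base, whereas here it comes in with 6.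
- Comparison: on diastereocontrol the two plans are equal (facial bias there, aldol plus inversion here). The chosen plan is preferred because its stereocentres are made on a carbonyl-free chain that cannot racemise.

Alternative 2: The cut takes ring B apart (C1'–C2', C2'–C3', C5'–C6'). It leaves the alkyne A3, which already holds ring C and both stereocentres, and the carbene complex A4, (CO)5Cr=C(OMe)C(OMe)=CH2 of zerovalent chromium. Forward, the alkyne inserts into the Cr=C bond, CO inserts, the dienylketene closes, and (NH4)2Ce(NO3)6 releases the quinone A5, which Na2S2O4 would reduce to 30.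
- In its favour: the para relationship of the two ring B oxygens is intrinsic to this benzannulation, the terminal alkyne fixes the regiochemistry, ring B needs no protecting groups and only one reduction follows. In bond-forming power (three bonds, one ring) it equals step 11, and its end game is shorter.
- Against it: the annulation runs on A3, the most fragile compound of the plan (β-aryloxy ketone, acidic C3–H, propargylic C2–O1), under heating. Making A3 as one enantiomer is as large a problem as the target's core, chromium is stoichiometric, the α-methoxyvinyl carbene is not a routine reagent, and the ceric oxidation must spare ring A.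
- Comparison: the chosen plan runs its annulation early on the robust 18 and keeps the carbonyl out until step 15. It is longer but mechanistically less exposed.

Alternative 3: The cut is C4a–C5; ring A is unfolded to the β-keto ester chain of the dihydropyranone A6. Forward, mild base forms the extended enolate, C4a attacks the ester carbon in a Claisen (Dieckmann-type) condensation, and enolisation aromatises ring A to the 5,7-diol A7.
- In its favour: the C4 carbonyl is present from the outset, which is better than the chosen plan on that point. A6 could come from an asymmetric hetero-Diels–Alder reaction of 4, and the logic mirrors polyketide folding.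
- Against it: A7 needs two more O-methylations. The C5 hydroxyl is hydrogen-bonded to the carbonyl and needs base and forcing conditions, under which ring C can open and C2 and C3 can epimerise. The condensation itself exposes C3–H and the C2–O1 bond to base, and it forms one ring bond against three in step 11.
- Comparison: both plans build a ring A whose oxygen pattern is that of commercial phloroglucinol derivatives, so on step economy for ring A they are equal and neither is ideal. The chosen plan delivers the three oxygens already differentiated.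

Key step: step 11

Assumption: (R)-4-benzyloxazolidin-2-one (5) and methoxyacetyl chloride (6) are taken as commercial; 6 replaces methoxyacetic acid and saves an activation step.

Remark on the structures: 18 (1S,2S) and 25 (2S,3S) are the syn series; inversion at the benzylic carbon gives trans 27 (2R,3S), and C3 is named R in 29 and 30 only because C4 gains priority as a carbonyl. No structure needed correcting; the design changes are an amine-free acetylide, acid-free handling of 18 and buffered desilylation.

## Route

Step 1
Reactants: 1 2-methoxyhydroquinone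
Product: 2 1,4-bis(benzyloxy)-2-methoxybenzene
Conditions: BnBr (2.3 equiv), K2CO3 (3 equiv), DMF, 60 °C, N2
Reagents that add atoms: benzyl bromide, BrCc1ccccc1
Why: Williamson etherification of both phenols; benzyl ethers survive organolithium, heat, fluoride and DDQ and leave by hydrogenolysis at the end.

Step 2
Reactants: 2 1,4-bis(benzyloxy)-2-methoxybenzene
Product: 4 2,5-bis(benzyloxy)-4-methoxybenzaldehyde, via aryl iminium chloride 3 (not isolated)
Conditions: POCl3 (1.5 equiv), DMF, 0 → 70 °C; then aq. NaOAc, rt
Reagents that add atoms: N,N-dimethylformamide, CN(C)C=O; water, O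
Why: Vilsmeier–Haack formylation; the position para to OMe and ortho to OBn is the only one activated by two oxygens, as in other 1,2,4-trialkoxybenzenes, and hydrolysis of the iminium salt should give the 2,4,5-trioxygenated aldehyde.

Step 3
Reactants: 5 (R)-4-benzyloxazolidin-2-one; 6 methoxyacetyl chloride
Product: 7 (R)-4-benzyl-3-(methoxyacetyl)oxazolidin-2-one
Conditions: n-BuLi (1.0 equiv), THF, −78 °C; then 6, −78 → 0 °C
Reagents that add atoms: none
Why: N-acylation of the lithiated oxazolidinone by the acid chloride, a standard way to load the auxiliary.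

Step 4
Reactants: 7 (R)-4-benzyl-3-(methoxyacetyl)oxazolidin-2-one; 4 2,5-bis(benzyloxy)-4-methoxybenzaldehyde
Product: 10 (R)-4-benzyl-3-[(2R,3S)-3-[2,5-bis(benzyloxy)-4-methoxyphenyl]-3-hydroxy-2-methoxypropanoyl]oxazolidin-2-one, via boron enolate 8 (not isolated), via boron aldolate 9 (not isolated)
Conditions: Bu2BOTf (1.1 equiv), Et3N (1.3 equiv), CH2Cl2, −78 → 0 °C; 4, −78 → 0 °C; then pH 7 buffer, MeOH, 30% H2O2, 0 °C
Reagents that add atoms: none
Why: Evans syn glycolate aldol: the Z boron enolate reacts through a closed Zimmerman–Traxler chair on the face away from the benzyl group, which should set C2 (R) and C3 (S) together as the syn pair; the (R) auxiliary is chosen because this enantiomeric series leads to the target after inversion at the carbinol carbon.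

Step 5
Reactants: 10 (R)-4-benzyl-3-[(2R,3S)-3-[2,5-bis(benzyloxy)-4-methoxyphenyl]-3-hydroxy-2-methoxypropanoyl]oxazolidin-2-one
Product: 11 (R)-4-benzyl-3-[(2R,3S)-3-[2,5-bis(benzyloxy)-4-methoxyphenyl]-3-(tert-butyldimethylsilyloxy)-2-methoxypropanoyl]oxazolidin-2-one
Conditions: TBSOTf (1.3 equiv), 2,6-lutidine (2 equiv), CH2Cl2, −78 → 0 °C
Reagents that add atoms: tert-butyldimethylsilyl trifluoromethanesulfonate, CC(C)(C)[Si](C)(C)OS(=O)(=O)C(F)(F)F
Why: Silylation of the hindered benzylic hydroxyl with a silyl triflate and a hindered base; the ether blocks retro-aldol cleavage and protects the hydroxyl through reduction, acetylide alkylation and the thermal annulation.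

Step 6
Reactants: 11 (R)-4-benzyl-3-[(2R,3S)-3-[2,5-bis(benzyloxy)-4-methoxyphenyl]-3-(tert-butyldimethylsilyloxy)-2-methoxypropanoyl]oxazolidin-2-one
Product: 12 (2S,3S)-3-[2,5-bis(benzyloxy)-4-methoxyphenyl]-3-(tert-butyldimethylsilyloxy)-2-methoxypropan-1-ol
Conditions: LiBH4 (2 equiv), MeOH (2 equiv), THF, 0 °C → rt
Reagents that add atoms: none
Why: Reductive cleavage of the imide by LiBH4 should release the primary alcohol and the recoverable auxiliary without touching either stereocentre; the descriptor at C2 changes only through the priority rules.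

Step 7
Reactants: 12 (2S,3S)-3-[2,5-bis(benzyloxy)-4-methoxyphenyl]-3-(tert-butyldimethylsilyloxy)-2-methoxypropan-1-ol
Product: 13 (2S,3S)-3-[2,5-bis(benzyloxy)-4-methoxyphenyl]-3-(tert-butyldimethylsilyloxy)-2-methoxypropyl trifluoromethanesulfonate
Conditions: Tf2O (1.2 equiv), 2,6-lutidine (1.5 equiv), CH2Cl2, −78 °C; cold aqueous work-up, used at once
Reagents that add atoms: trifluoromethanesulfonic anhydride, O=S(=O)(OS(=O)(=O)C(F)(F)F)C(F)(F)F
Why: Low-temperature triflation of a primary alcohol; a triflate is needed because the carbon is β-branched and β-oxygenated and a halide or tosylate would react too slowly with an acetylide.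

Step 8
Reactants: 14 chloroacetaldehyde dimethyl acetal
Product: 16 methoxyacetylene, via sodium methoxyacetylide 15 (not isolated)
Conditions: NaNH2 (3.1 equiv), liquid NH3, −33 °C; then cold brine, −70 °C; distilled into THF at −78 °C
Reagents that add atoms: none
Why: Double β-elimination (methanol, then HCl) by sodium amide is the classical route to alkoxyacetylenes; water liberates the volatile alkyne, which is kept as a cold, amine-free THF solution.

Step 9
Reactants: 16 methoxyacetylene; 13 (2S,3S)-3-[2,5-bis(benzyloxy)-4-methoxyphenyl]-3-(tert-butyldimethylsilyloxy)-2-methoxypropyl trifluoromethanesulfonate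
Product: 18 tert-butyl{[(1S,2S)-1-[2,5-bis(benzyloxy)-4-methoxyphenyl]-2,5-dimethoxypent-4-yn-1-yl]oxy}dimethylsilane, via lithium methoxyacetylide 17 (not isolated)
Conditions: 16 (1.6 equiv), n-BuLi (1.5 equiv), THF, −78 °C; then 13, DMPU, −78 → −20 °C; aq. NaHCO3 work-up, Et3N-deactivated silica
Reagents that add atoms: none
Why: SN2 alkylation of a lithium alkoxyacetylide by a primary triflate in THF/DMPU; the acetylide is made from isolated 16 because generating it with a lithium amide would leave a secondary amine that competes for the triflate, and the acid-labile ynol ether is kept basic throughout.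

Step 10
Reactants: 19 3-ethoxycyclobut-2-en-1-one
Product: 20 3-methoxycyclobut-2-en-1-one
Conditions: MeOH (solvent), camphorsulfonic acid (cat.), rt; solid K2CO3, filtration; short-path distillation
Reagents that add atoms: methanol, CO
Why: Acid-catalysed alkoxy exchange of a vinylogous ester (addition of methanol at C3, loss of ethanol), driven by the solvent; any 3,3-dialkoxycyclobutanone formed by conjugate addition should lose alcohol again on distillation.

Step 11
Reactants: 20 3-methoxycyclobut-2-en-1-one; 18 tert-butyl{[(1S,2S)-1-[2,5-bis(benzyloxy)-4-methoxyphenyl]-2,5-dimethoxypent-4-yn-1-yl]oxy}dimethylsilane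
Product: 25 2-[(2S,3S)-3-[2,5-bis(benzyloxy)-4-methoxyphenyl]-3-(tert-butyldimethylsilyloxy)-2-methoxypropyl]-3,5-dimethoxyphenol, via vinylketene 21 (not isolated), via vinylcyclobutenone 22 (not isolated), via dienylketene 23 (not isolated), via cyclohexadienone 24 (not isolated)
Conditions: 20 (2 equiv, two portions), toluene, 80 °C then 110 °C, Ar; then K2CO3, MeOH, rt
Reagents that add atoms: none
Why: Heating opens 20 by 4π electrocyclic cleavage to vinylketene 21, which adds the ynol ether 18 across its C=C bond in a (2+2) step to give 22; a second 4π opening gives dienylketene 23, 6π electrocyclisation gives 24, and tautomerisation gives phenol 25. The closest known reaction type is the Danheiser benzannulation of cyclobutenones with alkoxy- or siloxyalkynes to resorcinol monoethers. Ring A is closed by the 6π electrocyclisation (C8–C8a) after the (2+2) step has made C4a–C8a and C5–C6. No stereocentre is formed, and the two existing ones lie outside the reacting π system and have no acidic hydrogen, so neutral heating should leave them alone. The selectivity needed is the regiochemistry of the ketene–alkyne addition: the alkyne carbon remote from OMe is the nucleophilic one and bonds to the ketene carbonyl carbon, so the chain ends ortho to the new hydroxyl and the alkyne methoxy group meta to it. A methoxy ynol ether has no β-hydrogen on oxygen and cannot fragment to a ketene by retro-ene reaction at these temperatures. Excess 20 allows for ketene dimerisation, and the basic methanol treatment should return any phenol acylated by 21.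

Step 12
Reactants: 25 2-[(2S,3S)-3-[2,5-bis(benzyloxy)-4-methoxyphenyl]-3-(tert-butyldimethylsilyloxy)-2-methoxypropyl]-3,5-dimethoxyphenol
Product: 26 2-[(2S,3S)-3-[2,5-bis(benzyloxy)-4-methoxyphenyl]-3-hydroxy-2-methoxypropyl]-3,5-dimethoxyphenol
Conditions: TBAF (1.5 equiv), AcOH (1.5 equiv), THF, rt
Reagents that add atoms: none
Why: Fluoride cleaves the secondary benzylic silyl ether; acetic acid buffers the medium so that the electron-rich phenol is not held as a phenoxide in air.

Step 13
Reactants: 26 2-[(2S,3S)-3-[2,5-bis(benzyloxy)-4-methoxyphenyl]-3-hydroxy-2-methoxypropyl]-3,5-dimethoxyphenol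
Product: 27 (2R,3S)-2-[2,5-bis(benzyloxy)-4-methoxyphenyl]-3,5,7-trimethoxychromane
Conditions: PPh3 (1.5 equiv), DIAD (1.5 equiv), THF, 0 °C → rt
Reagents that add atoms: none
Why: Intramolecular Mitsunobu etherification: the phenol is the acidic partner and 6-exo-tet SN2 displacement of the benzylic oxyphosphonium inverts C2, so the syn chain should give the 2,3-trans ring; any leakage through the benzylic cation should also favour the trans, diequatorial ring.

Step 14
Reactants: 27 (2R,3S)-2-[2,5-bis(benzyloxy)-4-methoxyphenyl]-3,5,7-trimethoxychromane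
Product: 28 (2R,3S)-2-[2,5-bis(benzyloxy)-4-methoxyphenyl]-3,5,7-trimethoxychroman-4-ol (C4 epimers)
Conditions: DDQ (1.3 equiv), CH2Cl2/H2O (10:1), 0 °C → rt
Reagents that add atoms: water, O
Why: DDQ abstracts hydride from C4, whose cation is stabilised by O1 and C5–OMe (ortho) and C7–OMe (para), and water captures it; this is the established C4 functionalisation of 5,7-dialkoxyflavans, and the C4 configuration does not matter because it is oxidised next.

Step 15
Reactants: 28 (2R,3S)-2-[2,5-bis(benzyloxy)-4-methoxyphenyl]-3,5,7-trimethoxychroman-4-ol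
Product: 29 (2R,3R)-2-[2,5-bis(benzyloxy)-4-methoxyphenyl]-3,5,7-trimethoxychroman-4-one
Conditions: Dess–Martin periodinane (1.5 equiv), NaHCO3, CH2Cl2, rt
Reagents that add atoms: none
Why: Buffered Dess–Martin oxidation of a secondary benzylic alcohol under neutral conditions that should not enolise C3; both C4 epimers converge on one ketone.

Step 16
Reactants: 29 (2R,3R)-2-[2,5-bis(benzyloxy)-4-methoxyphenyl]-3,5,7-trimethoxychroman-4-one
Product: 30 (2R,3R)-2-(2,5-dihydroxy-4-methoxyphenyl)-3,5,7-trimethoxychroman-4-one
Conditions: H2 (1 atm), 10% Pd/C, EtOAc/MeOH, rt; filtered and concentrated under Ar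
Reagents that add atoms: none
Why: Hydrogenolysis of the two aryl benzyl ethers under neutral conditions; the donor-deactivated aryl ketone and the C2–O1 bond should survive a short reaction, and the hydroquinone is handled under inert gas.

## Compound list

1 | 2-methoxyhydroquinone | COc1cc(O)ccc1O | starting material
2 | 1,4-bis(benzyloxy)-2-methoxybenzene | COc1cc(OCc2ccccc2)ccc1OCc1ccccc1 | intermediate
3 | [2,5-bis(benzyloxy)-4-methoxybenzylidene]dimethyliminium chloride | C[N+](C)=Cc1cc(OCc2ccccc2)c(OC)cc1OCc1ccccc1.[Cl-] | intermediate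
4 | 2,5-bis(benzyloxy)-4-methoxybenzaldehyde | O=Cc1cc(OCc2ccccc2)c(OC)cc1OCc1ccccc1 | intermediate
5 | (R)-4-benzyloxazolidin-2-one | O=C1N[C@H](Cc2ccccc2)CO1 | starting material
6 | methoxyacetyl chloride | COCC(Cl)=O | starting material
7 | (R)-4-benzyl-3-(methoxyacetyl)oxazolidin-2-one | COCC(=O)N1[C@H](Cc2ccccc2)COC1=O | intermediate
8 | (R)-4-benzyl-3-[(Z)-1-(dibutylboranyloxy)-2-methoxyethenyl]oxazolidin-2-one | CCCCB(CCCC)O/C(=C\OC)N1[C@H](Cc2ccccc2)COC1=O | intermediate
9 | dibutylborinate of 10 at the C3 oxygen | O=C([C@H](OC)[C@@H](OB(CCCC)CCCC)c1cc(OCc2ccccc2)c(OC)cc1OCc1ccccc1)N1[C@H](Cc2ccccc2)COC1=O | intermediate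
10 | (R)-4-benzyl-3-[(2R,3S)-3-[2,5-bis(benzyloxy)-4-methoxyphenyl]-3-hydroxy-2-methoxypropanoyl]oxazolidin-2-one | O=C([C@H](OC)[C@@H](O)c1cc(OCc2ccccc2)c(OC)cc1OCc1ccccc1)N1[C@H](Cc2ccccc2)COC1=O | intermediate
11 | (R)-4-benzyl-3-[(2R,3S)-3-[2,5-bis(benzyloxy)-4-methoxyphenyl]-3-(tert-butyldimethylsilyloxy)-2-methoxypropanoyl]oxazolidin-2-one | O=C([C@H](OC)[C@@H](O[Si](C)(C)C(C)(C)C)c1cc(OCc2ccccc2)c(OC)cc1OCc1ccccc1)N1[C@H](Cc2ccccc2)COC1=O | intermediate
12 | (2S,3S)-3-[2,5-bis(benzyloxy)-4-methoxyphenyl]-3-(tert-butyldimethylsilyloxy)-2-methoxypropan-1-ol | OC[C@H](OC)[C@@H](O[Si](C)(C)C(C)(C)C)c1cc(OCc2ccccc2)c(OC)cc1OCc1ccccc1 | intermediate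
13 | (2S,3S)-3-[2,5-bis(benzyloxy)-4-methoxyphenyl]-3-(tert-butyldimethylsilyloxy)-2-methoxypropyl trifluoromethanesulfonate | FC(F)(F)S(=O)(=O)OC[C@H](OC)[C@@H](O[Si](C)(C)C(C)(C)C)c1cc(OCc2ccccc2)c(OC)cc1OCc1ccccc1 | intermediate
14 | chloroacetaldehyde dimethyl acetal | COC(CCl)OC | starting material
15 | sodium methoxyacetylide | [Na+].[C-]#COC | intermediate
16 | methoxyacetylene | C#COC | intermediate
17 | lithium methoxyacetylide | [Li+].[C-]#COC | intermediate
18 | tert-butyl{[(1S,2S)-1-[2,5-bis(benzyloxy)-4-methoxyphenyl]-2,5-dimethoxypent-4-yn-1-yl]oxy}dimethylsilane | COC#CC[C@H](OC)[C@@H](O[Si](C)(C)C(C)(C)C)c1cc(OCc2ccccc2)c(OC)cc1OCc1ccccc1 | intermediate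
19 | 3-ethoxycyclobut-2-en-1-one | CCOC1=CC(=O)C1 | starting material
20 | 3-methoxycyclobut-2-en-1-one | COC1=CC(=O)C1 | intermediate
21 | 3-methoxybuta-1,3-dien-1-one | C=C(OC)C=C=O | intermediate
22 | 2-[(2S,3S)-3-[2,5-bis(benzyloxy)-4-methoxyphenyl]-3-(tert-butyldimethylsilyloxy)-2-methoxypropyl]-3-methoxy-4-(1-methoxyethenyl)cyclobut-2-en-1-one (C4 epimers) | C=C(OC)C1C(OC)=C(C[C@H](OC)[C@@H](O[Si](C)(C)C(C)(C)C)c2cc(OCc3ccccc3)c(OC)cc2OCc2ccccc2)C1=O | intermediate
23 | (3E)-2-[(2S,3S)-3-[2,5-bis(benzyloxy)-4-methoxyphenyl]-3-(tert-butyldimethylsilyloxy)-2-methoxypropyl]-3,5-dimethoxyhexa-1,3,5-trien-1-one | C=C(OC)/C=C(/OC)C(C[C@H](OC)[C@@H](O[Si](C)(C)C(C)(C)C)c1cc(OCc2ccccc2)c(OC)cc1OCc1ccccc1)=C=O | intermediate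
24 | 2-[(2S,3S)-3-[2,5-bis(benzyloxy)-4-methoxyphenyl]-3-(tert-butyldimethylsilyloxy)-2-methoxypropyl]-3,5-dimethoxycyclohexa-2,4-dien-1-one | O=C1CC(OC)=CC(OC)=C1C[C@H](OC)[C@@H](O[Si](C)(C)C(C)(C)C)c1cc(OCc2ccccc2)c(OC)cc1OCc1ccccc1 | intermediate
25 | 2-[(2S,3S)-3-[2,5-bis(benzyloxy)-4-methoxyphenyl]-3-(tert-butyldimethylsilyloxy)-2-methoxypropyl]-3,5-dimethoxyphenol | COc1cc(O)c(C[C@H](OC)[C@@H](O[Si](C)(C)C(C)(C)C)c2cc(OCc3ccccc3)c(OC)cc2OCc2ccccc2)c(OC)c1 | intermediate
26 | 2-[(2S,3S)-3-[2,5-bis(benzyloxy)-4-methoxyphenyl]-3-hydroxy-2-methoxypropyl]-3,5-dimethoxyphenol | COc1cc(O)c(C[C@H](OC)[C@@H](O)c2cc(OCc3ccccc3)c(OC)cc2OCc2ccccc2)c(OC)c1 | intermediate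
27 | (2R,3S)-2-[2,5-bis(benzyloxy)-4-methoxyphenyl]-3,5,7-trimethoxychromane | COc1cc(OC)c2c(c1)O[C@H](c1cc(OCc3ccccc3)c(OC)cc1OCc1ccccc1)[C@@H](OC)C2 | intermediate
28 | (2R,3S)-2-[2,5-bis(benzyloxy)-4-methoxyphenyl]-3,5,7-trimethoxychroman-4-ol (C4 epimers) | COc1cc(OC)c2c(c1)O[C@H](c1cc(OCc3ccccc3)c(OC)cc1OCc1ccccc1)[C@@H](OC)C2O | intermediate
29 | (2R,3R)-2-[2,5-bis(benzyloxy)-4-methoxyphenyl]-3,5,7-trimethoxychroman-4-one | COc1cc(OC)c2c(c1)O[C@H](c1cc(OCc3ccccc3)c(OC)cc1OCc1ccccc1)[C@@H](OC)C2=O | intermediate
30 | (2R,3R)-2-(2,5-dihydroxy-4-methoxyphenyl)-3,5,7-trimethoxychroman-4-one | COc1cc(OC)c2c(c1)O[C@H](c1cc(O)c(OC)cc1O)[C@@H](OC)C2=O | target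

## Step count and least certain steps

Total: 16 steps. Longest linear sequence: 13 steps (1, 2, 4, 5, 6, 7, 9, 11, 12, 13, 14, 15, 16).

**Step 11 (key step).** The most likely failure is loss of the electron-rich vinylketene to dimerisation, oligomerisation or acylation of the product before the hindered ynol ether intercepts it. The second ring opening may also stall at the lower temperature, and forcing it could degrade the ynol ether. The fallback buys ring A instead of building it and sets out from 13. 5-Methoxyresorcinol would be protected (MOMCl, NaH) as 1-methoxy-3,5-bis(methoxymethoxy)benzene F1, lithiated between the two acetal oxygens (n-BuLi, THF, 0 °C) and alkylated with 13 to give tert-butyl{(1S,2S)-1-[2,5-bis(benzyloxy)-4-methoxyphenyl]-2-methoxy-3-[4-methoxy-2,6-bis(methoxymethoxy)phenyl]propoxy}dimethylsilane F2. HCl in methanol would remove the acetals and the silyl ether to give 2-[(2S,3S)-3-[2,5-bis(benzyloxy)-4-methoxyphenyl]-3-hydroxy-2-methoxypropyl]-5-methoxybenzene-1,3-diol F3. Mitsunobu closure, in which the two phenols are equivalent, would give (2R,3S)-2-[2,5-bis(benzyloxy)-4-methoxyphenyl]-3,7-dimethoxychroman-5-ol F4, and MeI/K2CO3 would return to the route at 27.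

**Step 9.** Slow C-alkylation by the weakly nucleophilic, thermally fragile acetylide may let elimination of the triflate compete, and the ynol ether may be hydrated to an ester on contact with acid during purification. The fallback uses a sturdier nucleophile and a sturdier alkyne partner and sets out from 13. Lithium (trimethylsilyl)acetylide in THF/DMPU would give tert-butyl{[(1S,2S)-1-[2,5-bis(benzyloxy)-4-methoxyphenyl]-2-methoxy-5-(trimethylsilyl)pent-4-yn-1-yl]oxy}dimethylsilane F5, and K2CO3 in methanol would give tert-butyl{[(1S,2S)-1-[2,5-bis(benzyloxy)-4-methoxyphenyl]-2-methoxypent-4-yn-1-yl]oxy}dimethylsilane F6. Lithiation, oxidation of the acetylide with lithium tert-butyl peroxide to the ynolate and O-silylation with iPr3SiOTf would give {[(4S,5S)-5-[2,5-bis(benzyloxy)-4-methoxyphenyl]-5-(tert-butyldimethylsilyloxy)-4-methoxypent-1-yn-1-yl]oxy}tri(propan-2-yl)silane F7. Heating F7 with 20 as in step 11 would give 2-[(2S,3S)-3-[2,5-bis(benzyloxy)-4-methoxyphenyl]-3-(tert-butyldimethylsilyloxy)-2-methoxypropyl]-5-methoxy-3-[tri(propan-2-yl)silyloxy]phenol F8. TBAF would remove both silyl groups to reach the triol F3 described above, which goes on through F4 to 27.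

**Step 10.** Conjugate addition of methanol may stop at the 3,3-dialkoxycyclobutanone, and the strained ring may be lost to acid or on distillation. The fallback alkylates the enol instead of exchanging the ether and sets out from 19. Dilute aqueous HCl would give cyclobutane-1,3-dione F9, and O-methylation of this acidic enol with Me3SiCHN2 in methanol/ether would return to the route at 20.

**Step 13.** Ionisation of the oxyphosphonium intermediate at the electron-rich benzylic carbon may erode the stereospecificity at C2 and open an elimination path to the enol ether. The fallback gives up inversion and relies on thermodynamic control: 26 would be treated with a catalytic Brønsted acid (camphorsulfonic acid, CH2Cl2) so that the benzylic cation is captured by the phenol in the more stable 2,3-trans ring. It arrives at 27 directly and makes no new compound.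

**Step 14.** Hydride abstraction at C2, which is activated by O1 and by ring B, may compete with that at C4, and the C4 cation may be trapped by ring A of a second molecule. The fallback lowers the donor strength of ring B before the oxidation and sets out from 27. Hydrogenolysis would give 2-methoxy-5-[(2R,3S)-3,5,7-trimethoxychroman-2-yl]benzene-1,4-diol F10, and Ac2O/pyridine would give 2-methoxy-5-[(2R,3S)-3,5,7-trimethoxychroman-2-yl]-1,4-phenylene diacetate F11. DDQ in wet CH2Cl2 would then give 2-[(2R,3S)-4-hydroxy-3,5,7-trimethoxychroman-2-yl]-5-methoxy-1,4-phenylene diacetate F12, and Dess–Martin oxidation would give 2-methoxy-5-[(2R,3R)-3,5,7-trimethoxy-4-oxochroman-2-yl]-1,4-phenylene diacetate F13. Mild deacetylation (NH4OAc, aqueous methanol) would come back to the route at 30.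

## Further compounds

F1 | step 11 | 1-methoxy-3,5-bis(methoxymethoxy)benzene | COCOc1cc(OC)cc(OCOC)c1
F2 | step 11 | tert-butyl{(1S,2S)-1-[2,5-bis(benzyloxy)-4-methoxyphenyl]-2-methoxy-3-[4-methoxy-2,6-bis(methoxymethoxy)phenyl]propoxy}dimethylsilane | COCOc1cc(OC)cc(OCOC)c1C[C@H](OC)[C@@H](O[Si](C)(C)C(C)(C)C)c1cc(OCc2ccccc2)c(OC)cc1OCc1ccccc1
F3 | step 11 | 2-[(2S,3S)-3-[2,5-bis(benzyloxy)-4-methoxyphenyl]-3-hydroxy-2-methoxypropyl]-5-methoxybenzene-1,3-diol | COc1cc(O)c(C[C@H](OC)[C@@H](O)c2cc(OCc3ccccc3)c(OC)cc2OCc2ccccc2)c(O)c1
F4 | step 11 | (2R,3S)-2-[2,5-bis(benzyloxy)-4-methoxyphenyl]-3,7-dimethoxychroman-5-ol | COc1cc(O)c2c(c1)O[C@H](c1cc(OCc3ccccc3)c(OC)cc1OCc1ccccc1)[C@@H](OC)C2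
F5 | step 9 | tert-butyl{[(1S,2S)-1-[2,5-bis(benzyloxy)-4-methoxyphenyl]-2-methoxy-5-(trimethylsilyl)pent-4-yn-1-yl]oxy}dimethylsilane | C[Si](C)(C)C#CC[C@H](OC)[C@@H](O[Si](C)(C)C(C)(C)C)c1cc(OCc2ccccc2)c(OC)cc1OCc1ccccc1
F6 | step 9 | tert-butyl{[(1S,2S)-1-[2,5-bis(benzyloxy)-4-methoxyphenyl]-2-methoxypent-4-yn-1-yl]oxy}dimethylsilane | C#CC[C@H](OC)[C@@H](O[Si](C)(C)C(C)(C)C)c1cc(OCc2ccccc2)c(OC)cc1OCc1ccccc1
F7 | step 9 | {[(4S,5S)-5-[2,5-bis(benzyloxy)-4-methoxyphenyl]-5-(tert-butyldimethylsilyloxy)-4-methoxypent-1-yn-1-yl]oxy}tri(propan-2-yl)silane | CC(C)[Si](OC#CC[C@H](OC)[C@@H](O[Si](C)(C)C(C)(C)C)c1cc(OCc2ccccc2)c(OC)cc1OCc1ccccc1)(C(C)C)C(C)C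
F8 | step 9 | 2-[(2S,3S)-3-[2,5-bis(benzyloxy)-4-methoxyphenyl]-3-(tert-butyldimethylsilyloxy)-2-methoxypropyl]-5-methoxy-3-[tri(propan-2-yl)silyloxy]phenol | COc1cc(O)c(C[C@H](OC)[C@@H](O[Si](C)(C)C(C)(C)C)c2cc(OCc3ccccc3)c(OC)cc2OCc2ccccc2)c(O[Si](C(C)C)(C(C)C)C(C)C)c1
F9 | step 10 | cyclobutane-1,3-dione | O=C1CC(=O)C1
F0 | step 13 | none | none
F10 | step 14 | 2-methoxy-5-[(2R,3S)-3,5,7-trimethoxychroman-2-yl]benzene-1,4-diol | COc1cc(OC)c2c(c1)O[C@H](c1cc(O)c(OC)cc1O)[C@@H](OC)C2
F11 | step 14 | 2-methoxy-5-[(2R,3S)-3,5,7-trimethoxychroman-2-yl]-1,4-phenylene diacetate | COc1cc(OC)c2c(c1)O[C@H](c1cc(OC(C)=O)c(OC)cc1OC(C)=O)[C@@H](OC)C2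
F12 | step 14 | 2-[(2R,3S)-4-hydroxy-3,5,7-trimethoxychroman-2-yl]-5-methoxy-1,4-phenylene diacetate (C4 epimers) | COc1cc(OC)c2c(c1)O[C@H](c1cc(OC(C)=O)c(OC)cc1OC(C)=O)[C@@H](OC)C2O
F13 | step 14 | 2-methoxy-5-[(2R,3R)-3,5,7-trimethoxy-4-oxochroman-2-yl]-1,4-phenylene diacetate | COc1cc(OC)c2c(c1)O[C@H](c1cc(OC(C)=O)c(OC)cc1OC(C)=O)[C@@H](OC)C2=O
A1 | alternative 1 | (2S)-2-[2,5-bis(benzyloxy)-4-methoxyphenyl]-5,7-dimethoxy-2H-chromene | COc1cc(OC)c2c(c1)O[C@H](c1cc(OCc3ccccc3)c(OC)cc1OCc1ccccc1)C=C2
A2 | alternative 1 | (2R,3S,4S)-2-[2,5-bis(benzyloxy)-4-methoxyphenyl]-5,7-dimethoxychromane-3,4-diol | COc1cc(OC)c2c(c1)O[C@H](c1cc(OCc3ccccc3)c(OC)cc1OCc1ccccc1)[C@@H](O)[C@H]2O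
A3 | alternative 2 | (2R,3R)-2-ethynyl-3,5,7-trimethoxychroman-4-one | COc1cc(OC)c2c(c1)O[C@H](C#C)[C@@H](OC)C2=O
A4 | alternative 2 | pentacarbonyl[methoxy(1-methoxyethenyl)methylidene]chromium | COC(=[Cr])C(OC)=C.[C-]#[O+].[C-]#[O+].[C-]#[O+].[C-]#[O+].[C-]#[O+]
A5 | alternative 2 | 2-methoxy-5-[(2R,3R)-3,5,7-trimethoxy-4-oxochroman-2-yl]cyclohexa-2,5-diene-1,4-dione | COc1cc(OC)c2c(c1)O[C@H](C1=CC(=O)C(OC)=CC1=O)[C@@H](OC)C2=O
A6 | alternative 3 | methyl 4-[(2R,3R)-2-[2,5-bis(benzyloxy)-4-methoxyphenyl]-3-methoxy-4-oxo-3,4-dihydro-2H-pyran-6-yl]-3-oxobutanoate | COC(=O)CC(=O)CC1=CC(=O)[C@H](OC)[C@@H](c2cc(OCc3ccccc3)c(OC)cc2OCc2ccccc2)O1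
A7 | alternative 3 | (2R,3R)-2-[2,5-bis(benzyloxy)-4-methoxyphenyl]-5,7-dihydroxy-3-methoxychroman-4-one | Oc1cc(O)c2c(c1)O[C@H](c1cc(OCc3ccccc3)c(OC)cc1OCc1ccccc1)[C@@H](OC)C2=O
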